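**Retrosynthetic overview**
1. Flavone 8 ⇒ break O1–C2: the pyranone ring is closed last, by a dehydrogenative 6-endo oxa-Michael cyclisation of the unprotected 2'-hydroxychalcone 6.
2. Chalcone 6 ⇒ break Cα=Cβ: Claisen–Schmidt condensation of acetophenone 3 with 3-hydroxy-4,5-dimethoxybenzaldehyde 4 (B ring bought intact).
3. Acetophenone 3 ⇒ two nuclear C-methylations of phloroacetophenone 1 (A ring bought; it is symmetric, so either ortho-OH closes to the same flavone).
4. Ring order: rings A and B are purchased; ring C is the only ring made (step 3); no protecting groups.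

Assumption: the target has no stereocentre, so "single enantiomer" needs no stereocontrol; the only stereo-element on the way is the E-alkene of 6, which is consumed in step 3.

**Step 1**
Reactants: 1 2',4',6'-trihydroxyacetophenone (phloroacetophenone, commercial monohydrate)
Product: 3 2',4',6'-trihydroxy-3',5'-dimethylacetophenone, via 3'-methylphloroacetophenone 2 (not isolated)
Conditions: MeI (2.2 equiv), NaOMe (2.5 equiv), MeOH, 0 °C → reflux, 3 h; AcOH quench, chromatography/recrystallisation
Reagents that add atoms: iodomethane (MeI), SMILES CI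
Why: The phloroglucinolate anion reacts as a vinylogous enolate, so in MeOH with Na+ the soft electrophile MeI alkylates the two free ring carbons (base-mediated nuclear C-methylation, SN2), and limiting MeI to about 2 equiv holds back the dearomatised gem-dimethyl by-product (moderate yield expected, mono- and trimethyl by-products separated).

**Step 2**
Reactants: 3 2',4',6'-trihydroxy-3',5'-dimethylacetophenone; 4 3-hydroxy-4,5-dimethoxybenzaldehyde
Product: 6 (E)-2',4',6',3-tetrahydroxy-4,5-dimethoxy-3',5'-dimethylchalcone, via racemic aldol adduct 5 (not isolated)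
Conditions: 50% aq. KOH (ca. 12 equiv), EtOH, N2, 0 °C → rt, 48 h; then cold 2 M HCl to pH 3 at 0 °C, filter
Reagents that add atoms: none
Why: Claisen–Schmidt condensation (crossed aldol, then E1cB dehydration to the thermodynamic E-enone): only the methyl ketone can enolise, the 3-oxido group of 4 is meta to CHO and does not deactivate it, and the chalcone polyanion stays open in strong base so cold acidification delivers 6 (any trace of flavanone 7 is harmless because step 3 equilibrates the two).

**Step 3**
Reactants: 6 (E)-2',4',6',3-tetrahydroxy-4,5-dimethoxy-3',5'-dimethylchalcone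
Product: 8 5,7,3'-trihydroxy-4',5'-dimethoxy-6,8-dimethylflavone, via racemic flavanone 7 (not isolated)
Conditions: 3,3',5,5'-tetra-tert-butyl-4,4'-diphenoquinone (1.2 equiv), DBU (3 equiv), degassed DMF, Ar, dark, 50 °C, 16 h; then cold 1 M HCl, triturate solid with hexane/CH2Cl2
Reagents that add atoms: none
Why: Proposed new method: a base-triggered transfer-dehydrogenative oxa-Michael cyclisation in which DBU ionises the 2'-OH, 6-endo-trig oxa-Michael addition forms the O1–C2 bond and gives the C3-enolate of flavanone 7, and the sterically shielded diphenoquinone removes the C2–H (allylic to the enolate, α to oxygen and benzylic, so a strong hydride donor) as hydride or as e–/H• to give the flavone irreversibly while 6, 7 and the enolate keep equilibrating, with no aurone possible because oxygen only ever attacks Cβ; the closest known reaction types are DDQ/chloranil dehydrogenation of flavanones through their enols, flavin-dependent desaturation of enolates, and the use of this quinone as a 2e–/2H+ acceptor alongside free phenols and DBU in oxidative NHC catalysis.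

**Compound list**
1 | 2',4',6'-trihydroxyacetophenone (phloroacetophenone) | CC(=O)c1c(O)cc(O)cc1O | starting material
2 | 2',4',6'-trihydroxy-3'-methylacetophenone (not isolated) | CC(=O)c1c(O)cc(O)c(C)c1O | intermediate
3 | 2',4',6'-trihydroxy-3',5'-dimethylacetophenone | CC(=O)c1c(O)c(C)c(O)c(C)c1O | intermediate
4 | 3-hydroxy-4,5-dimethoxybenzaldehyde | COc1cc(C=O)cc(O)c1OC | starting material
5 | (±)-3-hydroxy-3-(3-hydroxy-4,5-dimethoxyphenyl)-1-(2,4,6-trihydroxy-3,5-dimethylphenyl)propan-1-one (racemic aldol adduct, not isolated) | COc1cc(C(O)CC(=O)c2c(O)c(C)c(O)c(C)c2O)cc(O)c1OC | intermediate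
6 | (2E)-3-(3-hydroxy-4,5-dimethoxyphenyl)-1-(2,4,6-trihydroxy-3,5-dimethylphenyl)prop-2-en-1-one (the chalcone) | COc1cc(/C=C/C(=O)c2c(O)c(C)c(O)c(C)c2O)cc(O)c1OC | intermediate
7 | (±)-5,7,3'-trihydroxy-4',5'-dimethoxy-6,8-dimethylflavanone (racemic at C2, reacts as its C3-enolate, not isolated) | COc1cc(C2CC(=O)c3c(O)c(C)c(O)c(C)c3O2)cc(O)c1OC | intermediate
8 | 5,7,3'-trihydroxy-4',5'-dimethoxy-6,8-dimethylflavone (achiral) | COc1cc(-c2cc(=O)c3c(O)c(C)c(O)c(C)c3o2)cc(O)c1OC | target

**Totals**
Total step count: 3. Longest linear sequence: 3 (1 → 3 → 6 → 8; aldehyde 4 is used as bought).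

**Steps most likely to fail, with fallbacks**

Step 3 (proposed new step). Risks: hydride transfer from the enolate may be slower than one-electron oxidation of the phenoxides by the quinone, giving oligomers, or the 4'-oxido chalcone may cyclise too slowly. The fallback sets out from 6 and comes back at 8 with known chemistry that separates ring closure from oxidation. Chalcone 6 is isomerised with NaOAc in refluxing EtOH to the isolated flavanone 7. This is then heated with I2 (0.2 equiv) in DMSO at 120 °C under N2: the enol of 7 is iodinated to trans-(±)-3-iodo-5,7,3'-trihydroxy-4',5'-dimethoxy-6,8-dimethylflavanone F5 (not isolated), which loses HI to give 8, while DMSO re-oxidises HI to I2.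

Step 2. Risk: the polyanion of unprotected 3 may enolise and condense poorly, giving low conversion and Cannizzaro loss of 4. The fallback sets out from 3 (with 4) and comes back at 7. Ketone 3 is treated with MOMCl (2.2 equiv) and DIPEA in CH2Cl2 at 0 °C to give 1-[2-hydroxy-4,6-bis(methoxymethoxy)-3,5-dimethylphenyl]ethanone F2; the hydrogen-bonded 2-OH stays free. Aldehyde 4 is treated with MOMCl/DIPEA to give 3,4-dimethoxy-5-(methoxymethoxy)benzaldehyde F3. Claisen–Schmidt condensation of the two (KOH, EtOH/H2O, rt) gives (E)-3-[3,4-dimethoxy-5-(methoxymethoxy)phenyl]-1-[2-hydroxy-4,6-bis(methoxymethoxy)-3,5-dimethylphenyl]prop-2-en-1-one F4. Treatment with 3 M HCl in MeOH at 60 °C removes the three MOM groups and closes the freed chalcone to flavanone 7, which is isolated and put into the step 3 conditions, where DBU re-opens and enolises it.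

Step 1. Risk: over-methylation (gem-dimethyl dearomatisation), O-methylation, or difficult separation of mono-, di- and trimethyl products. The fallback sets out from 1 and comes back at 3. A double Mannich reaction of 1 with aqueous formaldehyde and dimethylamine (EtOH, rt) gives 1-[3,5-bis(dimethylaminomethyl)-2,4,6-trihydroxyphenyl]ethanone F1. Hydrogenolysis of both benzylic C–N bonds (H2, 5 bar, Pd/C, AcOH/MeOH, 60 °C) gives 3. Each nuclear position takes only one aminomethyl group, so over-alkylation is not possible.

**Further compounds**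
F1 | step 1 | 1-[3,5-bis(dimethylaminomethyl)-2,4,6-trihydroxyphenyl]ethanone | CC(=O)c1c(O)c(CN(C)C)c(O)c(CN(C)C)c1O
F2 | step 2 | 1-[2-hydroxy-4,6-bis(methoxymethoxy)-3,5-dimethylphenyl]ethanone | CC(=O)c1c(O)c(C)c(OCOC)c(C)c1OCOC
F3 | step 2 | 3,4-dimethoxy-5-(methoxymethoxy)benzaldehyde | COCOc1cc(C=O)cc(OC)c1OC
F4 | step 2 | (E)-3-[3,4-dimethoxy-5-(methoxymethoxy)phenyl]-1-[2-hydroxy-4,6-bis(methoxymethoxy)-3,5-dimethylphenyl]prop-2-en-1-one | COCOc1cc(/C=C/C(=O)c2c(O)c(C)c(OCOC)c(C)c2OCOC)cc(OC)c1OC
F5 | step 3 | trans-(±)-3-iodo-5,7,3'-trihydroxy-4',5'-dimethoxy-6,8-dimethylflavanone (racemic, one enantiomer drawn) | O=C1c2c(O)c(C)c(O)c(C)c2O[C@@H](c2cc(O)c(OC)c(OC)c2)[C@@H]1I
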